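**Strategy.** Ring C is disconnected at O1–C8a and C3–C4. Both bonds are formed in one flask from a trans-chalcone epoxide whose aroyl ring A carries fluorine at the future C8a. BF3 opens the epoxide at the benzylic carbon (future C3) and the aroyl group migrates to it from the future C2 (C3–C4). The enolate oxygen of the resulting 3-oxopropanal, the former epoxide oxygen, then displaces fluoride at C8a (O1–C8a). The step exploits the C4 carbonyl, which lies ortho to C8a on ring A and activates it, and the O1–C2–C3 unit, a masked enol. The labile C3 stereocentre is set afterwards by transfer hydrogenation under dynamic kinetic resolution.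

Key step: step 5

Assumption: the target is the (3R)-isoflavanone (chroman-4-one numbering; ring A benzo ring, ring B 3-aryl group, ring C pyranone ring), and 2,6-dibromo-4-fluoroanisole and 3-hydroxy-4,5-dimethoxybenzaldehyde are taken as commercial.

**Step 1**
Reactants: 1 2,6-dibromo-4-fluoroanisole
Product: 3 1,3-bis(benzyloxy)-5-fluoro-2-methoxybenzene, via monobenzyl ether 2 (not isolated)
Conditions: BnOH (excess), CuI (cat.), 3,4,7,8-tetramethyl-1,10-phenanthroline (cat.), Cs2CO3, toluene, 110 °C
Reagents that add atoms: benzyl alcohol, OCc1ccccc1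
Why: Ullmann-type copper-catalysed C–O coupling should replace both equivalent aryl bromides by benzyloxy groups, while the C–F bond is inert to copper and is kept as the leaving group for step 5.

**Step 2**
Reactants: 3 1,3-bis(benzyloxy)-5-fluoro-2-methoxybenzene
Product: 4 1-[2,4-bis(benzyloxy)-6-fluoro-3-methoxyphenyl]-2-chloroethan-1-one
Conditions: ClCH2COCl, SnCl4, CH2Cl2, −40 to −10 °C
Reagents that add atoms: chloroacetyl chloride, ClCC(Cl)=O
Why: Friedel–Crafts acylation should occur at the only free position type (C4 and C6 are equivalent), which is ortho and para to the two benzyloxy groups and ortho to fluorine; the ketone formed deactivates the ring against a second acylation.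

**Step 3**
Reactants: 5 3-hydroxy-4,5-dimethoxybenzaldehyde
Product: 6 3-(benzyloxy)-4,5-dimethoxybenzaldehyde
Conditions: BnBr, K2CO3, DMF, rt
Reagents that add atoms: benzyl bromide, BrCc1ccccc1
Why: Williamson etherification of the phenol protects the ring B hydroxyl as a benzyl ether that is removed with the others in the last step.

**Step 4**
Reactants: 4 1-[2,4-bis(benzyloxy)-6-fluoro-3-methoxyphenyl]-2-chloroethan-1-one; 6 3-(benzyloxy)-4,5-dimethoxybenzaldehyde
Product: 8 racemic trans-[3-[3-(benzyloxy)-4,5-dimethoxyphenyl]oxiran-2-yl][2,4-bis(benzyloxy)-6-fluoro-3-methoxyphenyl]methanone, via chlorohydrin 7 (not isolated)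
Conditions: aq NaOH, Bu4NHSO4 (cat.), CH2Cl2, 0 °C to rt
Reagents that add atoms: none
Why: Darzens condensation: the chloroketone enolate adds to the aldehyde and the chlorohydrin alkoxide closes by intramolecular SN2 displacement to the trans-epoxy ketone, whose two centres need no control because step 5 erases them.

**Step 5**
Reactants: 8 racemic trans-epoxy ketone
Product: 10 5,7-bis(benzyloxy)-3-[3-(benzyloxy)-4,5-dimethoxyphenyl]-6-methoxy-4H-chromen-4-one, via formyl ketone 9 (not isolated)
Conditions: BF3·OEt2 (0.5 equiv), CH2Cl2, 0 °C; then Cs2CO3, DMSO, CH2Cl2 distilled off, 90 °C (one flask)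
Reagents that add atoms: none
Why: BF3 coordinates the epoxide oxygen, the benzylic C–O bond (future C3) ionises and the aroyl group shifts 1,2 from the future C2 to C3, which forms C3–C4 and leaves the epoxide oxygen on C2 as the formyl oxygen of 9 (Meinwald-type acyl shift of chalcone epoxides, the classical entry to 2-aryl-3-oxopropanals). Cs2CO3 then deprotonates the enol of 9 and its oxygen adds to C8a and expels fluoride, which forms O1–C8a; the closest known type is the base-mediated SNAr ring closure of 2-fluoroaroyl 1,3-dicarbonyl compounds to chromones. Ring C closes by a 6-endo-trig addition–elimination at the aromatic carbon ortho to the C4 carbonyl. No stereocentre is carried through: both epoxide centres are erased, C3 of 9 is enolised and 10 is achiral, so C3 is left for step 6. The step needs acyl migration in preference to hydride migration or fluoride capture, which the benzylic cation and a short cold contact with BF3 should favour, and ring closure at one defined carbon, which is secured because C8a carries the only leaving group on ring A, so the methoxy group cannot end up at C8.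

**Step 6**
Reactants: 10 5,7-bis(benzyloxy)-3-[3-(benzyloxy)-4,5-dimethoxyphenyl]-6-methoxy-4H-chromen-4-one
Product: 12 (3R,4R)-5,7-bis(benzyloxy)-3-[3-(benzyloxy)-4,5-dimethoxyphenyl]-6-methoxychroman-4-ol, via racemic isoflavanone 11 (not isolated)
Conditions: RuCl[(R,R)-TsDPEN](p-cymene) (cat.), HCO2H/Et3N (amine in excess), EtOAc, 40 °C
Reagents that add atoms: none
Why: Noyori–Ikariya transfer hydrogenation: the ruthenium hydride should first reduce C2=C3 conjugately to 11, which racemises through its enol under Et3N while the (R,R)-catalyst reduces the (3R)-ketone faster to the (4R)-carbinol with hydride entering trans to ring B, so that dynamic kinetic resolution gives the cis (3R,4R) alcohol and sets C3.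

**Step 7**
Reactants: 12 (3R,4R)-chroman-4-ol
Product: 13 (3R)-5,7-bis(benzyloxy)-3-[3-(benzyloxy)-4,5-dimethoxyphenyl]-6-methoxychroman-4-one
Conditions: DMP, pyridine, CH2Cl2, 0 °C to rt
Reagents that add atoms: none
Why: Dess–Martin oxidation under weakly buffered, non-enolising conditions should return the C4 ketone without touching the C3 centre.

**Step 8**
Reactants: 13 (3R)-tribenzyl isoflavanone
Product: 14 (3R)-5,7-dihydroxy-3-(3-hydroxy-4,5-dimethoxyphenyl)-6-methoxychroman-4-one
Conditions: H2 (1 atm), Pd/C, EtOAc/MeOH, rt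
Reagents that add atoms: none
Why: Hydrogenolysis of the three aryl benzyl ethers under neutral conditions should free the phenols without enolising C3; the reaction is stopped at the end of hydrogen uptake to spare the C4 ketone.

**Compound list**
1 | 2,6-dibromo-4-fluoroanisole | COc1c(Br)cc(F)cc1Br | starting material
2 | 1-(benzyloxy)-3-bromo-5-fluoro-2-methoxybenzene (not isolated) | COc1c(Br)cc(F)cc1OCc1ccccc1 | intermediate
3 | 1,3-bis(benzyloxy)-5-fluoro-2-methoxybenzene | COc1c(OCc2ccccc2)cc(F)cc1OCc1ccccc1 | intermediate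
4 | 1-[2,4-bis(benzyloxy)-6-fluoro-3-methoxyphenyl]-2-chloroethan-1-one | COc1c(OCc2ccccc2)cc(F)c(C(=O)CCl)c1OCc1ccccc1 | intermediate
5 | 3-hydroxy-4,5-dimethoxybenzaldehyde | COc1cc(C=O)cc(O)c1OC | starting material
6 | 3-(benzyloxy)-4,5-dimethoxybenzaldehyde | COc1cc(C=O)cc(OCc2ccccc2)c1OC | intermediate
7 | 1-[2,4-bis(benzyloxy)-6-fluoro-3-methoxyphenyl]-3-[3-(benzyloxy)-4,5-dimethoxyphenyl]-2-chloro-3-hydroxypropan-1-one (racemic diastereomers, formed as alkoxide, not isolated) | O=C(c1c(F)cc(OCc2ccccc2)c(OC)c1OCc1ccccc1)C(Cl)C(O)c1cc(OC)c(OC)c(OCc2ccccc2)c1 | intermediate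
8 | trans-[3-[3-(benzyloxy)-4,5-dimethoxyphenyl]oxiran-2-yl][2,4-bis(benzyloxy)-6-fluoro-3-methoxyphenyl]methanone (racemic; the 2S,3R enantiomer is drawn) | O=C(c1c(F)cc(OCc2ccccc2)c(OC)c1OCc1ccccc1)[C@H]1O[C@@H]1c1cc(OC)c(OC)c(OCc2ccccc2)c1 | intermediate
9 | 3-[2,4-bis(benzyloxy)-6-fluoro-3-methoxyphenyl]-2-[3-(benzyloxy)-4,5-dimethoxyphenyl]-3-oxopropanal (racemic, largely enol, not isolated) | O=CC(c1cc(OC)c(OC)c(OCc2ccccc2)c1)C(=O)c1c(F)cc(OCc2ccccc2)c(OC)c1OCc1ccccc1 | intermediate
10 | 5,7-bis(benzyloxy)-3-[3-(benzyloxy)-4,5-dimethoxyphenyl]-6-methoxy-4H-chromen-4-one | COc1cc(C2=COc3cc(OCc4ccccc4)c(OC)c(OCc4ccccc4)c3C2=O)cc(OCc2ccccc2)c1OC | intermediate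
11 | racemic 5,7-bis(benzyloxy)-3-[3-(benzyloxy)-4,5-dimethoxyphenyl]-6-methoxychroman-4-one (not isolated) | COc1cc(C2COc3cc(OCc4ccccc4)c(OC)c(OCc4ccccc4)c3C2=O)cc(OCc2ccccc2)c1OC | intermediate
12 | (3R,4R)-5,7-bis(benzyloxy)-3-[3-(benzyloxy)-4,5-dimethoxyphenyl]-6-methoxychroman-4-ol (3,4-cis) | COc1cc([C@@H]2COc3cc(OCc4ccccc4)c(OC)c(OCc4ccccc4)c3[C@@H]2O)cc(OCc2ccccc2)c1OC | intermediate
13 | (3R)-5,7-bis(benzyloxy)-3-[3-(benzyloxy)-4,5-dimethoxyphenyl]-6-methoxychroman-4-one | COc1cc([C@@H]2COc3cc(OCc4ccccc4)c(OC)c(OCc4ccccc4)c3C2=O)cc(OCc2ccccc2)c1OC | intermediate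
14 | (3R)-5,7-dihydroxy-3-(3-hydroxy-4,5-dimethoxyphenyl)-6-methoxychroman-4-one | COc1cc([C@@H]2COc3cc(O)c(OC)c(O)c3C2=O)cc(O)c1OC | target

**Step count.** Total: 8 steps. Longest linear sequence: 7 steps (1, 2, 4, 5, 6, 7, 8).

**Steps most likely to fail**

Step 5. The stabilised enolate of 9 may attack the donor-rich ring A too slowly, so that retro-Claisen loss of the formyl group or fluoride capture of the benzylic cation takes over. The fallback sets out from epoxide 8 and comes back at 11, the intermediate of step 6. It moves the ring closure to the isoflavanone oxidation level, where a primary alkoxide is the nucleophile. BF3·OEt2 in CH2Cl2 followed by aqueous NaOH in THF would cleave the formyl group of 9 and give 1-[2,4-bis(benzyloxy)-6-fluoro-3-methoxyphenyl]-2-[3-(benzyloxy)-4,5-dimethoxyphenyl]ethan-1-one F1. Paraformaldehyde and K2CO3 in DMSO should hydroxymethylate it to the hydroxymethyl ketone F2, whose alkoxide displaces fluoride in the same flask to give racemic isoflavanone 11. Isolated 11 then enters the conditions of step 6, where only the carbonyl reduction under dynamic kinetic resolution remains, and gives 12.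

Step 6. Conjugate reduction of the hindered 5-benzyloxychromone may stall, facial or cis selectivity may be poor, or the electron-rich benzylic carbinol may ionise and eliminate. The fallback sets out from 10 and comes back at 13. LiBH(s-Bu)3 in THF at −78 °C should reduce C2=C3 to racemic 11, which is isolated and resolved by preparative chromatography on a chiral stationary phase to give 13 directly. The unwanted (3S)-tribenzyl isoflavanone F3 is racemised with catalytic DBU and recycled, and the oxidation of step 7 is not needed.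

Step 2. The Lewis acid may remove or shift the benzyl group ortho to the new ketone. The fallback sets out from 3 and comes back at 4. Directed ortho-lithiation with lithium 2,2,6,6-tetramethylpiperidide (LiTMP) in THF at −78 °C, at the position flanked by fluorine and benzyloxy, would give 2,4-bis(benzyloxy)-6-fluoro-3-methoxyphenyllithium F4. This is trapped at −78 °C with 2-chloro-N-methoxy-N-methylacetamide to give 4 without any Lewis acid.

**Further compounds**
F1 | step 5 | 1-[2,4-bis(benzyloxy)-6-fluoro-3-methoxyphenyl]-2-[3-(benzyloxy)-4,5-dimethoxyphenyl]ethan-1-one | O=C(Cc1cc(OC)c(OC)c(OCc2ccccc2)c1)c1c(F)cc(OCc2ccccc2)c(OC)c1OCc1ccccc1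
F2 | step 5 | racemic 1-[2,4-bis(benzyloxy)-6-fluoro-3-methoxyphenyl]-2-[3-(benzyloxy)-4,5-dimethoxyphenyl]-3-hydroxypropan-1-one | O=C(C(CO)c1cc(OC)c(OC)c(OCc2ccccc2)c1)c1c(F)cc(OCc2ccccc2)c(OC)c1OCc1ccccc1
F3 | step 6 | (3S)-5,7-bis(benzyloxy)-3-[3-(benzyloxy)-4,5-dimethoxyphenyl]-6-methoxychroman-4-one | COc1cc([C@H]2COc3cc(OCc4ccccc4)c(OC)c(OCc4ccccc4)c3C2=O)cc(OCc2ccccc2)c1OC
F4 | step 2 | 2,4-bis(benzyloxy)-6-fluoro-3-methoxyphenyllithium | [Li]c1c(F)cc(OCc2ccccc2)c(OC)c1OCc1ccccc1
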